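**Retrosynthetic overview**
- The triene is cut at the C(Me)–CH single bond next to the carbocycle: a cyclohexyl (E)-vinyl iodide plus a pyranone dienylboronate, joined last by Suzuki coupling.
- All four ring C–O bonds come from a cis-5,6-disubstituted cyclohexa-1,3-diene: singlet-oxygen [4+2] gives the two cis-1,4 oxygens, then osmylation of the remaining alkene on the peroxide face with acylative release gives the hydroxy acetate. The O–O bridge masks the other two oxygens until reduction.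
- The diene comes from an enone (dienyl triflate, methyl coupling), the enone from allylic oxidation of a cyclohexene made by an organocatalytic Diels–Alder reaction that sets the two carbon stereocentres.
- The pyranone arm comes from triketide cyclisation, O-methylation and a vinylogous aldol/dehydration with a borylated acrolein.
- Ring order: cyclohexene (step 1), dioxabicyclooctene (step 8), pyranone (step 11).

Assumption: compounds 1, 2, 17, 18 and 22 are purchased, and the sense of induction in step 1 follows the published facial model for this imidazolidinone (diene adds to the iminium face remote from the benzyl group).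

**Step 1**
Reactants: 1 acrolein; 2 (E)-3-methylpenta-1,3-diene
Product: 3 (1S,2S)-2,3-dimethylcyclohex-3-ene-1-carbaldehyde
Conditions: (5R)-5-benzyl-2,2,3-trimethylimidazolidin-4-one hydrochloride (20 mol%), MeCN/H2O 95:5, 0 °C to rt, excess 2
Reagents that add atoms: none
Why: Iminium-catalysed asymmetric Diels–Alder reaction; the endo transition state puts CHO and the ring methyl cis, the benzyl group blocks one iminium face to give (1S,2S), and the formyl-bearing carbon bonds to the methyl-bearing diene terminus ("ortho" rule).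

**Step 2**
Reactants: 3 (1S,2S)-2,3-dimethylcyclohex-3-ene-1-carbaldehyde
Product: 4 (3S,4S)-4-(2,2-dibromoethenyl)-2,3-dimethylcyclohex-1-ene
Conditions: CBr4, PPh3, CH2Cl2, 0 °C
Reagents that add atoms: carbon tetrabromide BrC(Br)(Br)Br
Why: Corey–Fuchs (Ramirez) dibromo-olefination is non-basic, so the epimerisable α-centre is untouched; minor Diels–Alder isomers are removed here.

**Step 3**
Reactants: 4 (3S,4S)-4-(2,2-dibromoethenyl)-2,3-dimethylcyclohex-1-ene
Product: 6 (3S,4S)-2,3-dimethyl-4-(prop-1-yn-1-yl)cyclohex-1-ene, via lithium acetylide 5 (not isolated)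
Conditions: n-BuLi (2.2 equiv), THF, −78 to 0 °C; then MeI, −78 °C to rt
Reagents that add atoms: iodomethane CI
Why: Second stage of the Corey–Fuchs reaction (Li–Br exchange, rearrangement, acetylide methylation); the propyne masks the side chain through the base and oxidation steps.

**Step 4**
Reactants: 6 (3S,4S)-2,3-dimethyl-4-(prop-1-yn-1-yl)cyclohex-1-ene
Product: 7 (4S,5S)-3,4-dimethyl-5-(prop-1-yn-1-yl)cyclohex-2-en-1-one
Conditions: Rh2(cap)4 (dirhodium tetrakis(caprolactamate), 1 mol%), t-BuOOH, K2CO3, CH2Cl2, rt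
Reagents that add atoms: tert-butyl hydroperoxide CC(C)(C)OO
Why: Radical allylic C–H oxidation at the only allylic methylene (next to the CH= terminus), the same site preference as in steroid 5-ene to 7-ketone oxidations.

**Step 5**
Reactants: 7 (4S,5S)-3,4-dimethyl-5-(prop-1-yn-1-yl)cyclohex-2-en-1-one
Product: 9 (5S,6R)-4,5-dimethyl-6-(prop-1-yn-1-yl)cyclohexa-1,3-dien-2-yl trifluoromethanesulfonate, via lithium dienolate 8 (not isolated)
Conditions: LiN(iPr)2, THF, −78 °C; then PhNTf2, −78 to 0 °C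
Reagents that add atoms: N-phenylbis(trifluoromethanesulfonimide) O=S(=O)(N(c1ccccc1)S(=O)(=O)C(F)(F)F)C(F)(F)F
Why: Kinetic deprotonation at the α′-methylene gives the cross-conjugated dienolate, and O-triflation fixes the 1,3-diene without touching the stereocentres.

**Step 6**
Reactants: 9 (5S,6R)-4,5-dimethyl-6-(prop-1-yn-1-yl)cyclohexa-1,3-dien-2-yl trifluoromethanesulfonate
Product: 10 (5S,6S)-1,3,6-trimethyl-5-(prop-1-yn-1-yl)cyclohexa-1,3-diene
Conditions: MeMgBr, Fe(acac)3 (5 mol%), THF/NMP, −30 °C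
Reagents that add atoms: methylmagnesium bromide C[Mg]Br
Why: Iron-catalysed Kumada-type coupling of an alkenyl triflate with a methyl Grignard reagent is fast at low temperature and leaves the internal alkyne alone.

**Step 7**
Reactants: 10 (5S,6S)-1,3,6-trimethyl-5-(prop-1-yn-1-yl)cyclohexa-1,3-diene
Product: 12 (5S,6S)-5-[(1E)-2-iodoprop-1-en-1-yl]-1,3,6-trimethylcyclohexa-1,3-diene, via alkenylzirconocene chloride 11 (not isolated)
Conditions: Cp2Zr(H)Cl (1.2 equiv), THF, rt to 40 °C; then I2, 0 °C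
Reagents that add atoms: iodine II
Why: syn-Hydrozirconation equilibrates zirconium onto the less hindered, methyl-bearing alkyne carbon, and iodinolysis with retention gives the (E)-iodide; the trisubstituted ring diene reacts much more slowly.

**Step 8**
Reactants: 12 (5S,6S)-5-[(1E)-2-iodoprop-1-en-1-yl]-1,3,6-trimethylcyclohexa-1,3-diene
Product: 13 (1R,4S,7S,8S)-8-[(1E)-2-iodoprop-1-en-1-yl]-1,5,7-trimethyl-2,3-dioxabicyclo[2.2.2]oct-5-ene
Conditions: O2, 5,10,15,20-tetraphenylporphyrin (cat.), white LED, CH2Cl2, −40 °C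
Reagents that add atoms: dioxygen O=O
Why: Singlet-oxygen [4+2] cycloaddition (Schenck photooxygenation) to the cyclic diene from the face opposite the two cis ring substituents, setting both bridgehead C–O centres cis to each other.

**Step 9**
Reactants: 13 (1R,4S,7S,8S)-8-[(1E)-2-iodoprop-1-en-1-yl]-1,5,7-trimethyl-2,3-dioxabicyclo[2.2.2]oct-5-ene
Product: 15 (1R,4S,5R,6S,7S,8S)-5-hydroxy-8-[(1E)-2-iodoprop-1-en-1-yl]-1,5,7-trimethyl-2,3-dioxabicyclo[2.2.2]octan-6-yl acetate, via osmate ester 14 (not isolated)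
Conditions: OsO4 (1.05 equiv), pyridine, CH2Cl2, −40 to 0 °C; then AcCl, 0 °C; then aq Na2SO3
Reagents that add atoms: osmium tetroxide O=[Os](=O)(=O)=O; acetyl chloride CC(Cl)=O
Why: Proposed new method: osmylation with acylative interception of the osmate ester. The [3+2] addition of OsO4 occurs on the peroxide face because the two endo substituents of the ethano bridge block the other face; the hexavalent osmium diolate is then acylated at its less hindered secondary alkoxide oxygen by N-acetylpyridinium, which breaks the chelate so the tertiary Os–O bond hydrolyses on work-up to give the secondary acetate and tertiary alcohol in one operation. Closest known reactions: Criegee osmylation, boronic-acid capture of osmate esters, and regioselective mono-acylation of dibutylstannylene acetals.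

**Step 10**
Reactants: 15 (1R,4S,5R,6S,7S,8S)-5-hydroxy-8-[(1E)-2-iodoprop-1-en-1-yl]-1,5,7-trimethyl-2,3-dioxabicyclo[2.2.2]octan-6-yl acetate
Product: 16 (1R,2S,3S,4S,5S,6R)-2,3,6-trihydroxy-4-[(1E)-2-iodoprop-1-en-1-yl]-2,5,6-trimethylcyclohexyl acetate
Conditions: Zn dust, AcOH, CH2Cl2, 0 °C to rt
Reagents that add atoms: none
Why: Reductive O–O cleavage with retention at both carbinol carbons releases the two masked hydroxyls; acetate and vinyl iodide are inert to Zn/AcOH at this temperature.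

**Step 11**
Reactants: 17 ethyl 2-methyl-3-oxopentanoate; 18 ethyl propanoate
Product: 20 6-ethyl-4-hydroxy-3,5-dimethyl-2H-pyran-2-one, via triketo ester 19 (not isolated)
Conditions: NaH then n-BuLi, THF, 0 °C; 18; aq HCl work-up; then 1,8-diazabicyclo[5.4.0]undec-7-ene (DBU), PhMe, reflux
Reagents that add atoms: none
Why: Dianion (Huckin–Weiler) Claisen acylation at the γ-carbon, then base-mediated lactonisation of the 3,5-diketo ester to the 4-hydroxy-2-pyranone.

**Step 12**
Reactants: 20 6-ethyl-4-hydroxy-3,5-dimethyl-2H-pyran-2-one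
Product: 21 6-ethyl-2-methoxy-3,5-dimethyl-4H-pyran-4-one
Conditions: MeOTf, CH2Cl2, rt; aq NaHCO3
Reagents that add atoms: methyl trifluoromethanesulfonate COS(=O)(=O)C(F)(F)F
Why: A hard methylating agent alkylates the lactone carbonyl oxygen, and loss of the proton gives the 2-methoxy-4-pyranone (Beak-type O-methylation).

**Step 13**
Reactants: 22 2-[(1E)-3,3-diethoxyprop-1-en-1-yl]-4,4,5,5-tetramethyl-1,3,2-dioxaborolane
Product: 23 (2E)-3-(4,4,5,5-tetramethyl-1,3,2-dioxaborolan-2-yl)prop-2-enal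
Conditions: 1 M HCl, acetone, rt
Reagents that add atoms: water O
Why: Acetal hydrolysis; the pinacol boronate and the E-alkene survive dilute acid.

**Step 14**
Reactants: 21 6-ethyl-2-methoxy-3,5-dimethyl-4H-pyran-4-one; 23 (2E)-3-(4,4,5,5-tetramethyl-1,3,2-dioxaborolan-2-yl)prop-2-enal
Product: 26 2-methoxy-3,5-dimethyl-6-[(2E,4E)-5-(4,4,5,5-tetramethyl-1,3,2-dioxaborolan-2-yl)penta-2,4-dien-2-yl]-4H-pyran-4-one, via lithium aldolate 24 (not isolated), via allylic mesylate 25 (not isolated)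
Conditions: LiN(SiMe3)2, THF, −78 °C; 23; then MsCl, −78 to 0 °C; then DBU, rt
Reagents that add atoms: none
Why: Vinylogous aldol addition of the lithiated 6-ethyl group (1,2 to the enal), then mesylation and E1cB elimination to the conjugated (E,E)-dienylboronate.

**Step 15**
Reactants: 16 (1R,2S,3S,4S,5S,6R)-2,3,6-trihydroxy-4-[(1E)-2-iodoprop-1-en-1-yl]-2,5,6-trimethylcyclohexyl acetate; 26 2-methoxy-3,5-dimethyl-6-[(2E,4E)-5-(4,4,5,5-tetramethyl-1,3,2-dioxaborolan-2-yl)penta-2,4-dien-2-yl]-4H-pyran-4-one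
Product: 27 amaurone A
Conditions: Pd(PPh3)4 (10 mol%), TlOEt, THF/H2O, rt, dark
Reagents that add atoms: none
Why: Suzuki–Miyaura coupling proceeds with retention of both alkene geometries; thallium ethoxide acceleration allows room temperature, which the acetate, free hydroxyls and light-sensitive triene tolerate.

**Compound list**
1 | acrolein | C=CC=O | starting material
2 | (E)-3-methylpenta-1,3-diene | C/C=C(C)/C=C | starting material
3 | (1S,2S)-2,3-dimethylcyclohex-3-ene-1-carbaldehyde | O=C[C@@H]1[C@H](C)C(C)=CCC1 | intermediate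
4 | (3S,4S)-4-(2,2-dibromoethenyl)-2,3-dimethylcyclohex-1-ene | BrC(Br)=C[C@@H]1[C@H](C)C(C)=CCC1 | intermediate
5 | lithium acetylide of 6 | [Li]C#C[C@@H]1[C@H](C)C(C)=CCC1 | intermediate
6 | (3S,4S)-2,3-dimethyl-4-(prop-1-yn-1-yl)cyclohex-1-ene | CC#C[C@@H]1[C@H](C)C(C)=CCC1 | intermediate
7 | (4S,5S)-3,4-dimethyl-5-(prop-1-yn-1-yl)cyclohex-2-en-1-one | CC#C[C@@H]1[C@H](C)C(C)=CC(=O)C1 | intermediate
8 | lithium cross-conjugated dienolate of 7 | CC#C[C@@H]1[C@H](C)C(C)=CC(O[Li])=C1 | intermediate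
9 | (5S,6R)-4,5-dimethyl-6-(prop-1-yn-1-yl)cyclohexa-1,3-dien-2-yl trifluoromethanesulfonate | CC#C[C@@H]1[C@H](C)C(C)=CC(OS(=O)(=O)C(F)(F)F)=C1 | intermediate
10 | (5S,6S)-1,3,6-trimethyl-5-(prop-1-yn-1-yl)cyclohexa-1,3-diene | CC#C[C@@H]1[C@H](C)C(C)=CC(C)=C1 | intermediate
11 | (E)-alkenylzirconocene chloride from 10 (Zr on the methyl-bearing carbon, trans to the ring) | Cl[Zr](C2C=CC=C2)(C3C=CC=C3)/C(C)=C/[C@@H]1[C@H](C)C(C)=CC(C)=C1 | intermediate
12 | (5S,6S)-5-[(1E)-2-iodoprop-1-en-1-yl]-1,3,6-trimethylcyclohexa-1,3-diene | I/C(C)=C/[C@@H]1[C@H](C)C(C)=CC(C)=C1 | intermediate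
13 | (1R,4S,7S,8S)-8-[(1E)-2-iodoprop-1-en-1-yl]-1,5,7-trimethyl-2,3-dioxabicyclo[2.2.2]oct-5-ene | I/C(C)=C/[C@@H]1[C@H](C)[C@]2(C)C=C(C)[C@H]1OO2 | intermediate
14 | cyclic dioxo-osmium diolate of 13, bis(pyridine) adduct (hexavalent osmium, on the peroxide face) | I/C(C)=C/[C@@H]1[C@H](C)[C@]2(C)[C@@H](O[Os]3(=O)=O)[C@@](C)(O3)[C@H]1OO2.c1ccncc1.c1ccncc1 | intermediate
15 | (1R,4S,5R,6S,7S,8S)-5-hydroxy-8-[(1E)-2-iodoprop-1-en-1-yl]-1,5,7-trimethyl-2,3-dioxabicyclo[2.2.2]octan-6-yl acetate | I/C(C)=C/[C@@H]1[C@H](C)[C@]2(C)[C@@H](OC(C)=O)[C@@](C)(O)[C@H]1OO2 | intermediate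
16 | (1R,2S,3S,4S,5S,6R)-2,3,6-trihydroxy-4-[(1E)-2-iodoprop-1-en-1-yl]-2,5,6-trimethylcyclohexyl acetate | I/C(C)=C/[C@@H]1[C@H](C)[C@@](C)(O)[C@@H](OC(C)=O)[C@@](C)(O)[C@H]1O | intermediate
17 | ethyl 2-methyl-3-oxopentanoate | CCC(=O)C(C)C(=O)OCC | starting material
18 | ethyl propanoate | CCC(=O)OCC | starting material
19 | ethyl 2,4-dimethyl-3,5-dioxoheptanoate (diastereomer mixture) | CCC(=O)C(C)C(=O)C(C)C(=O)OCC | intermediate
20 | 6-ethyl-4-hydroxy-3,5-dimethyl-2H-pyran-2-one | CCc1oc(=O)c(C)c(O)c1C | intermediate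
21 | 6-ethyl-2-methoxy-3,5-dimethyl-4H-pyran-4-one | CCc1oc(OC)c(C)c(=O)c1C | intermediate
22 | 2-[(1E)-3,3-diethoxyprop-1-en-1-yl]-4,4,5,5-tetramethyl-1,3,2-dioxaborolane | CCOC(OCC)/C=C/B1OC(C)(C)C(C)(C)O1 | starting material
23 | (2E)-3-(4,4,5,5-tetramethyl-1,3,2-dioxaborolan-2-yl)prop-2-enal | O=C/C=C/B1OC(C)(C)C(C)(C)O1 | intermediate
24 | lithium aldolate from 21 and 23 (diastereomer mixture) | COc1oc(C(C)C(O[Li])/C=C/B2OC(C)(C)C(C)(C)O2)c(C)c(=O)c1C | intermediate
25 | allylic mesylate from 24 (diastereomer mixture) | COc1oc(C(C)C(OS(C)(=O)=O)/C=C/B2OC(C)(C)C(C)(C)O2)c(C)c(=O)c1C | intermediate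
26 | 2-methoxy-3,5-dimethyl-6-[(2E,4E)-5-(4,4,5,5-tetramethyl-1,3,2-dioxaborolan-2-yl)penta-2,4-dien-2-yl]-4H-pyran-4-one | COc1oc(/C(C)=C/C=C/B2OC(C)(C)C(C)(C)O2)c(C)c(=O)c1C | intermediate
27 | amaurone A, (1R,2S,3S,4R,5S,6R)-2,3,6-trihydroxy-4-[(1E,3E,5E)-6-(6-methoxy-3,5-dimethyl-4-oxo-4H-pyran-2-yl)-2-methylhepta-1,3,5-trien-1-yl]-2,5,6-trimethylcyclohexyl acetate | COc1oc(/C(C)=C/C=C/C(C)=C/[C@@H]2[C@H](C)[C@@](C)(O)[C@@H](OC(C)=O)[C@@](C)(O)[C@H]2O)c(C)c(=O)c1C | target

**Step count**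
Total: 15 steps. Longest linear sequence: 11 steps (steps 1 to 10, then step 15).

**Steps most likely to fail, with fallbacks**

Step 1 (regiochemistry and endo selectivity of the Diels–Alder reaction). The terminal methyl of diene 2 directs "ortho" as needed, but the internal methyl pulls the other way, so a regioisomer may form in quantity. The fallback sets out from 1 and returns at 6. Commercial 3-methylpent-3-en-2-one is silylated (TBSOTf, Et3N) to (E)-tert-butyldimethyl[(3-methylpenta-1,3-dien-2-yl)oxy]silane F1. The silyloxy group then fixes the regiochemistry in a Diels–Alder reaction with 1 under a protonated oxazaborolidine catalyst, 1-(2-methylphenyl)-3,3-diphenyltetrahydro-1H,3H-pyrrolo[1,2-c][1,3,2]oxazaborole activated with HNTf2 (the antipode that gives the 1S,2S adduct, CH2Cl2, −78 °C). This gives (1S,2S)-4-[(tert-butyldimethylsilyl)oxy]-2,3-dimethylcyclohex-3-ene-1-carbaldehyde F2. CBr4/PPh3 gives tert-butyl{[(3S,4S)-4-(2,2-dibromoethenyl)-2,3-dimethylcyclohex-1-en-1-yl]oxy}dimethylsilane F3. n-BuLi then MeI gives tert-butyl{[(3S,4S)-2,3-dimethyl-4-(prop-1-yn-1-yl)cyclohex-1-en-1-yl]oxy}dimethylsilane F4. CsF/PhNTf2 converts the silyl enol ether into (3S,4S)-2,3-dimethyl-4-(prop-1-yn-1-yl)cyclohex-1-en-1-yl trifluoromethanesulfonate F5. Formate reduction (Pd(OAc)2, PPh3, HCO2H, Bu3N, DMF, 60 °C) removes the triflate and delivers 6.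

Step 4 (allylic oxidation in the presence of tertiary allylic and propargylic C–H bonds). The fallback sets out from 6 and returns at 7 by a non-radical, three-operation transposition. mCPBA epoxidises the ring alkene on the face away from the substituents to give 1,2-dimethyl-3-(prop-1-yn-1-yl)-7-oxabicyclo[4.1.0]heptane F6. Phenylselenide (PhSeSePh, NaBH4, EtOH) opens it at the secondary carbon to 1,2-dimethyl-6-(phenylselanyl)-3-(prop-1-yn-1-yl)cyclohexan-1-ol F7. H2O2 triggers selenoxide syn-elimination (Sharpless–Lauer), which can only go away from the quaternary carbinol, to give 1,6-dimethyl-5-(prop-1-yn-1-yl)cyclohex-2-en-1-ol F8. Pyridinium chlorochromate [C5H5NH][CrO3Cl] then effects the Babler–Dauben oxidative 1,3-transposition to enone 7.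

Step 9 (the proposed acylative interception). The osmate ester may resist acylation and simply give the diol on work-up, or acylation may be slow enough for pyridine to start a Kornblum–DeLaMare opening of the peroxide. The fallback sets out from 13 and returns at 15 with known chemistry in two operations. Catalytic OsO4 with N-methylmorpholine N-oxide in acetone/H2O (Upjohn dihydroxylation) gives (1R,4S,5R,6S,7S,8S)-8-[(1E)-2-iodoprop-1-en-1-yl]-1,5,7-trimethyl-2,3-dioxabicyclo[2.2.2]octane-5,6-diol F9. Ac2O in pyridine at 0 °C then acetylates the only secondary hydroxyl, the tertiary one being inert, to give 15.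

**Further compounds**
F1 | step 1 | (E)-tert-butyldimethyl[(3-methylpenta-1,3-dien-2-yl)oxy]silane | C/C=C(C)/C(=C)O[Si](C)(C)C(C)(C)C
F2 | step 1 | (1S,2S)-4-[(tert-butyldimethylsilyl)oxy]-2,3-dimethylcyclohex-3-ene-1-carbaldehyde | O=C[C@@H]1[C@H](C)C(C)=C(O[Si](C)(C)C(C)(C)C)CC1
F3 | step 1 | tert-butyl{[(3S,4S)-4-(2,2-dibromoethenyl)-2,3-dimethylcyclohex-1-en-1-yl]oxy}dimethylsilane | BrC(Br)=C[C@@H]1[C@H](C)C(C)=C(O[Si](C)(C)C(C)(C)C)CC1
F4 | step 1 | tert-butyl{[(3S,4S)-2,3-dimethyl-4-(prop-1-yn-1-yl)cyclohex-1-en-1-yl]oxy}dimethylsilane | CC#C[C@@H]1[C@H](C)C(C)=C(O[Si](C)(C)C(C)(C)C)CC1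
F5 | step 1 | (3S,4S)-2,3-dimethyl-4-(prop-1-yn-1-yl)cyclohex-1-en-1-yl trifluoromethanesulfonate | CC#C[C@@H]1[C@H](C)C(C)=C(OS(=O)(=O)C(F)(F)F)CC1
F6 | step 4 | 1,2-dimethyl-3-(prop-1-yn-1-yl)-7-oxabicyclo[4.1.0]heptane (oxirane trans to both ring substituents) | CC#C[C@@H]1[C@H](C)[C@@]2(C)O[C@H]2CC1
F7 | step 4 | 1,2-dimethyl-6-(phenylselanyl)-3-(prop-1-yn-1-yl)cyclohexan-1-ol (trans hydroxy selenide) | CC#C[C@@H]1[C@H](C)[C@@](C)(O)[C@H]([Se]c2ccccc2)CC1
F8 | step 4 | 1,6-dimethyl-5-(prop-1-yn-1-yl)cyclohex-2-en-1-ol | CC#C[C@@H]1[C@H](C)[C@@](C)(O)C=CC1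
F9 | step 9 | (1R,4S,5R,6S,7S,8S)-8-[(1E)-2-iodoprop-1-en-1-yl]-1,5,7-trimethyl-2,3-dioxabicyclo[2.2.2]octane-5,6-diol | I/C(C)=C/[C@@H]1[C@H](C)[C@]2(C)[C@@H](O)[C@@](C)(O)[C@H]1OO2
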